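## Structural features

The target is a 1,3-diacylated 2-arylglycerol: a three-carbon chain whose central carbon carries a tertiary hydroxyl group and a 2-hydroxy-4-methylphenyl ring (thymol-type benzene: side chain at C1, phenolic OH at C2, CH3 at C4), and whose two CH2O ends carry a 2-methylpropanoyl and a (2R)-2-methylbutanoyl group. There are two stereocentres and they are not adjacent: the α-carbon of the 2-methylbutanoate (R) and the benzylic tertiary carbinol (S). The carbinol carbon is stereogenic only because the two CH2O arms bear acyl groups that differ by one remote CH2, so it must be set while the arms are still very different, and that difference must then be preserved. Fragile points: in any monoester with a free primary OH, a 1,3-acyl shift (or a 1,2-shift relayed by the tertiary OH) is constitutionally degenerate but inverts the carbinol centre; the ortho-hydroxybenzylic tertiary alcohol can ionize towards an ortho-quinone methide under acid; the free phenol competes in acylations; the α-centre of the 2-methylbutanoyl group can be lost through a ketene. The real difficulty is therefore one carbon: a fully substituted benzylic carbinol that must be joined to the ring ortho to the phenol and para to CH3, in one absolute configuration, with two differentiated oxygenated arms. The key step exploits the 1,5-relationship between the phenolic oxygen on ring carbon C2 and the carbon of one CH2O arm (through C1 and the carbinol carbon): they can be tied into a five-membered lactone, a 3-hydroxybenzofuran-2(3H)-one. This puts one arm at the carboxyl level and the other at the CH2O level, masks the phenol, and lets the phenol oxygen deliver the electrophile to its own ortho carbon. Because the centre is defined only by which acid sits on which arm, the order of introducing the two acids decides which lactone enantiomer is needed; the plan fixes isobutyrate first.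

## Logic of the disconnections

10 to 7 and 9. The acyl C–O bond of the 2-methylbutanoate arm is cut. This makes the route convergent and brings in the costlier chiral acid last. It also means that 7, the only intermediate with a free primary hydroxyl group next to an ester, is consumed in the step that ends any possibility of a degenerate acyl shift. Gain: one stereocentre and five carbons are removed. Demand: the acylation must take the primary OH of 7 in the presence of its phenol and tertiary OH, with a base too weak to move the ester of 7 or to turn 9 into a ketene.

9 to 8. The C–Cl bond is cut; this is activation only. Demand: no base, so that the α-centre of 8 is kept.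

7 to 6. The two C–H bonds of the free CH2OH arm and the phenolic O–H are cut, which re-forms the aryl ester bond O1–C2 of a lactone. In 6 the two arms differ in oxidation level and the phenol is masked, so no protecting group is needed. Demand: hydride must go to the lactone carbonyl only, without free alkoxides that could move the isobutyrate.

6 to 3 and 4 (key disconnection). The ring-to-carbinol bond C3–C3a and the lactone bond O1–C2 are cut. In one sentence: 6 is made by an enantioselective, titanium-templated ortho-hydroxyalkylation of 4 with the keto group of 3 that closes to the lactone. The cut is made here because the hydroxyl group of 4 can direct C–C bond formation to its own ortho carbon and then capture the ester. The catalyst has to tell a chelated ester group from a CH2O-acyl group, not two near-identical arms. Gain: a bicyclic lactone with a fully substituted stereocentre goes back to two achiral compounds, one commercial and one a single step from commercial materials. Demand: attack at C6 of 4 (ortho to OH, para to CH3), not at C4 or C2; one face of the ketone of 3; ring closure before side reactions of 3.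

3 to 1 and 2. The CH2–O bond is cut, giving a carboxylate and an α-bromo ketone. Demand: a base weak enough to avoid enolization and self-condensation of 1 and 3.

## Other disconnections considered

Alternative 1: This is the route that comes to mind first. It cuts the two C–O bonds at the carbinol carbon and its CH2OH neighbour. The forward key step is a Sharpless asymmetric dihydroxylation (K2OsO2(OH)4, a bis-cinchona phthalazine ligand, K3Fe(CN)6, K2CO3) of the 1,1-disubstituted alkene A1, 2-[2-(benzyloxy)-4-methylphenyl]prop-2-en-1-yl 2-methylpropanoate, to the diol A2. Acylation with 9 and hydrogenolysis would then give 10. Grounds for preferring the chosen plan: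
- The osmium catalyst must distinguish an ortho-substituted aryl group from a CH2O-acyl group on a 1,1-disubstituted alkene, the pattern where the ligand pocket differentiates least.
- The medium is aqueous carbonate, in which A2 (a 1,3-diol monoester) can undergo the degenerate acyl shift that inverts its stereocentre.
- The aryl–carbon bond, the phenol protection and its removal need separate steps, about seven in all against five.
- The phenol is only a liability there, whereas the chosen plan uses it as directing and differentiating group.

Alternative 2: This cuts one acyl C–O bond and takes the stereochemistry from a desymmetrization. The forward key step is the enantiotopos-selective mono-acylation of the prochiral triol A3, 2-[2-(benzyloxy)-4-methylphenyl]propane-1,2,3-triol, which would be reached by aryl-metal addition to a protected dihydroxyacetone. The acylation would use a lipase with vinyl 2-methylpropanoate, or CuCl2 with a chiral bisoxazoline ligand (divalent copper) and 2-methylpropanoyl chloride, and would again give A2. Grounds for preferring the chosen plan: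
- The selectivity-determining event must choose between two identical CH2OH groups and has no predictive model; it can only be found by screening.
- The chemical catalysts for 2-substituted glycerols are developed for aroyl and sulfonyl transfer, not for α-branched aliphatic acyl groups.
- The C–C bond and the stereocentre are made in separate operations, and the sequence with protection is longer.
- The idea is kept, in a shorter protecting-group-free form, as the fallback for step 2.

Alternative 3: This cuts the CH2–O bond of the isobutyrate arm, modelled on the co-occurring epoxythymol esters. The forward key step is the regioselective opening at CH2 of the spiro-type epoxide A6 by 2 (carboxylate with an amine base). A6 would be made by Sharpless asymmetric epoxidation (Ti(OiPr)4, diethyl tartrate, t-BuOOH) of the allylic alcohol A4 to the epoxy alcohol A5, followed by acylation with 9. Final hydrogenolysis would give 10. Grounds for preferring the chosen plan: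
- The epoxide carbon is tertiary, benzylic and carries an ortho-oxygenated ring, so ionization at that carbon (opening at the wrong position with loss of configuration) competes with attack at CH2.
- The 2-aryl epoxy alcohol A5 is itself prone to titanium-mediated opening during its formation.
- The phenol again needs protection, and the sequence is about seven steps.
- No monoester problem arises, but the stereocentre rests on an epoxide that is the most labile compound of the route.

Key step: step 2

Assumption: the complex from (R)-BINOL and Ti(OiPr)4 is taken to leave the Re face of the chelated keto group of 3 open, as it does for glyoxylate esters in ene-type additions; if the first run shows the opposite sense, (S)-BINOL is used with no other change.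

## Steps

Step 1
Reactants: 1 ethyl 3-bromo-2-oxopropanoate (ethyl bromopyruvate); 2 2-methylpropanoic acid (isobutyric acid)
Product: 3 ethyl 3-[(2-methylpropanoyl)oxy]-2-oxopropanoate
Conditions: KHCO3 (1.1 equiv), DMF, 0 °C to rt
Reagents that add atoms: none
Why: SN2 displacement of the bromide of an α-bromo ketone by a carboxylate (O-alkylation of a carboxylate); the neighbouring carbonyl group accelerates the substitution and the weak bicarbonate base should avoid enolization and self-condensation of 1 and 3. No stereocentre is formed.

Step 2
Reactants: 3 ethyl 3-[(2-methylpropanoyl)oxy]-2-oxopropanoate; 4 3-methylphenol (m-cresol)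
Product: 6 [(3S)-3-hydroxy-6-methyl-2-oxo-2,3-dihydro-1-benzofuran-3-yl]methyl 2-methylpropanoate, via hydroxy ester 5 (not isolated)
Conditions: (R)-BINOL (22 mol %), Ti(OiPr)4 (20 mol %), 4 Å MS, toluene, 0 °C to rt; then TsOH·H2O (10 mol %), 50 °C
Reagents that add atoms: none
Why: Friedel–Crafts hydroxyalkylation with lactonization in the same flask. Phenol 4 exchanges with isopropoxide on (R)-(BINOLate)Ti(OiPr)2 to give a chiral aryloxide of tetravalent titanium, keto ester 3 binds the same metal through its ketone and ester carbonyl oxygens, and the ring carbon ortho to the Ti–O bond attacks the activated ketone through a six-membered cyclic transition state, after which proton loss restores the arene and gives 5. The closest known reaction type is the metal-aryloxide-templated, ortho-specific hydroxyalkylation of phenols and naphthols with pyruvate, trifluoropyruvate and glyoxylate esters, which is known in enantioselective form and is known to end in 3-hydroxybenzofuran-2(3H)-ones. The five-membered lactone ring closes by 5-exo-trig addition–elimination of the phenolic oxygen on the ethyl ester with loss of ethanol, promoted first by the titanium alkoxide and then by TsOH. The new stereocentre C3 is set in the C–C bond-forming step by the BINOLate ligand, which should leave the Re face of the chelated ketone open and so give the (S) configuration; the discrimination is between a chelated CO2Et group and a freely rotating CH2OC(O)iPr group, a far larger difference than that between the two CH2O arms of the target. Ortho and not para attack is secured by delivery inside the aryloxide–titanium–ketone array, and C6 of 4 reacts in preference to C2 because C2 is flanked by the methyl group. Chemoselectivity rests on the ketone of an α-keto ester being much more electrophilic than either ester group, and once the lactone has formed the carbinol carbon is α to a carbonyl group on a ring whose phenol is acylated, so it should neither ionize nor revert and the configuration is locked.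

Step 3
Reactants: 6 [(3S)-3-hydroxy-6-methyl-2-oxo-2,3-dihydro-1-benzofuran-3-yl]methyl 2-methylpropanoate
Product: 7 (2R)-2,3-dihydroxy-2-(2-hydroxy-4-methylphenyl)propyl 2-methylpropanoate
Conditions: BH3·SMe2 (2.0 equiv), NaBH4 (5 mol %), THF, 0 °C to rt; then MeOH, 0 °C
Reagents that add atoms: none
Why: Hydroxyl-directed borane reduction of an α-hydroxy ester: the tertiary OH forms an alkoxyborane that delivers hydride to the adjacent lactone carbonyl through a five-membered transition state, so the activated aryl lactone is reduced to the CH2OH arm and the phenol is released while the distal, α-branched isobutyrate is left alone. The medium holds boron-bound oxygens and no free alkoxide, which should keep the isobutyryl group from shifting to the new primary oxygen; no bond to the stereocentre is touched (the descriptor changes from S to R only because the ranking of the arms changes).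

Step 4
Reactants: 8 (2R)-2-methylbutanoic acid
Product: 9 (2R)-2-methylbutanoyl chloride
Conditions: (COCl)2 (1.2 equiv), DMF (cat.), CH2Cl2, 0 °C to rt; concentrate, use at once
Reagents that add atoms: oxalyl chloride, O=C(Cl)C(Cl)=O
Why: Acid chloride formation through the Vilsmeier-type chloroiminium species; no base is present and the α-carbon bears only alkyl groups, so neither enolization nor ketene formation should erode the (R) centre.

Step 5
Reactants: 7 (2R)-2,3-dihydroxy-2-(2-hydroxy-4-methylphenyl)propyl 2-methylpropanoate; 9 (2R)-2-methylbutanoyl chloride
Product: 10 (2S)-2-hydroxy-2-(2-hydroxy-4-methylphenyl)-3-[(2-methylpropanoyl)oxy]propyl (2R)-2-methylbutanoate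
Conditions: 9 (1.1 equiv), 2,4,6-collidine (2 equiv), CH2Cl2, −40 to 0 °C
Reagents that add atoms: none
Why: Chemoselective O-acylation of a primary alcohol with an acid chloride and a hindered weak base: as neutral nucleophiles the primary hydroxyl group is far more reactive than the hydrogen-bonded, ortho-substituted phenol (which collidine does not deprotonate) and the tertiary hydroxyl group. The same weak base should neither move the isobutyrate of 7 nor convert 9 into a ketene, so both stereocentres are carried into 10 unchanged (the carbinol descriptor changes from R to S only through the ranking of the arms).

## Compound list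

1 | ethyl 3-bromo-2-oxopropanoate (ethyl bromopyruvate) | CCOC(=O)C(=O)CBr | starting material
2 | 2-methylpropanoic acid (isobutyric acid) | CC(C)C(=O)O | starting material
3 | ethyl 3-[(2-methylpropanoyl)oxy]-2-oxopropanoate | CCOC(=O)C(=O)COC(=O)C(C)C | intermediate
4 | 3-methylphenol (m-cresol) | Cc1cccc(O)c1 | starting material
5 | ethyl (2S)-2-hydroxy-2-(2-hydroxy-4-methylphenyl)-3-[(2-methylpropanoyl)oxy]propanoate | CCOC(=O)[C@@](O)(COC(=O)C(C)C)c1ccc(C)cc1O | intermediate
6 | [(3S)-3-hydroxy-6-methyl-2-oxo-2,3-dihydro-1-benzofuran-3-yl]methyl 2-methylpropanoate | CC(C)C(=O)OC[C@]1(O)C(=O)Oc2cc(C)ccc12 | intermediate
7 | (2R)-2,3-dihydroxy-2-(2-hydroxy-4-methylphenyl)propyl 2-methylpropanoate | CC(C)C(=O)OC[C@](O)(CO)c1ccc(C)cc1O | intermediate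
8 | (2R)-2-methylbutanoic acid | CC[C@@H](C)C(=O)O | starting material
9 | (2R)-2-methylbutanoyl chloride | CC[C@@H](C)C(Cl)=O | intermediate
10 | (2S)-2-hydroxy-2-(2-hydroxy-4-methylphenyl)-3-[(2-methylpropanoyl)oxy]propyl (2R)-2-methylbutanoate | CC[C@@H](C)C(=O)OC[C@@](O)(COC(=O)C(C)C)c1ccc(C)cc1O | target

## Step count and least certain steps

Total step count: 5. Longest linear sequence: 4 steps (steps 1, 2, 3 and 5, from 1 to 10); step 4 is a one-step side branch.

Step 2 (key step). What may go wrong:
- poor facial selectivity, if 3 binds titanium through its acyloxy oxygen in competition with the 1,2-dicarbonyl chelate, or if a ligand-free titanium alkoxide pathway runs in the background;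
- slow turnover, because 4 is only moderately nucleophilic and the product can hold on to the metal;
- enolization and self-condensation of 3;
- attack para to the hydroxyl group if the reaction leaves the template.

The fallback changes the approach: the stereocentre is made by desymmetrization and not in the C–C bond-forming step. It sets out from 4. TiCl4-mediated ortho-hydroxyalkylation of 4 with diethyl oxomalonate (CH2Cl2, 0 °C) should give diethyl 2-hydroxy-2-(2-hydroxy-4-methylphenyl)propanedioate F1. Reduction with LiAlH4 in THF should give the achiral tetraol 2-(2-hydroxy-4-methylphenyl)propane-1,2,3-triol F2. Lipase-catalysed mono-acylation of one enantiotopic CH2OH arm (vinyl 2-methylpropanoate, immobilized Candida antarctica lipase B or a Burkholderia cepacia lipase, MTBE, rt) comes back to the route at 7. The enzyme is chosen by screening for the arm whose acylation gives 7; lipases leave phenols and tertiary alcohols alone, and the isobutyrate is the acyl group least prone to shift.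

Step 3. What may go wrong:
- transfer of the isobutyryl group to the newly formed primary oxygen, directly or relayed by the tertiary oxygen, while boron alkoxides are present; this is invisible in the constitution but inverts the carbinol centre and so erodes enantiomeric purity;
- partial over-reduction of the isobutyrate.

The fallback changes the approach: a benzyl ether arm, which neither migrates nor is reduced, is carried through the reduction and the isobutyrate is put on afterwards. It sets out from 4. The conditions of step 2 are applied with (S)-BINOL to ethyl 3-(benzyloxy)-2-oxopropanoate F3 (from diethyl oxalate and (benzyloxymethyl)magnesium chloride at −78 °C). The opposite ligand is needed because here the carbonyl-derived arm will carry the isobutyrate. This should give ethyl (2R)-3-(benzyloxy)-2-hydroxy-2-(2-hydroxy-4-methylphenyl)propanoate F4. LiBH4 in THF should reduce it to (2S)-3-(benzyloxy)-2-(2-hydroxy-4-methylphenyl)propane-1,2-diol F5. Acylation of the primary OH with 2-methylpropanoyl chloride and collidine, as in step 5, should give (2R)-3-(benzyloxy)-2-hydroxy-2-(2-hydroxy-4-methylphenyl)propyl 2-methylpropanoate F6. Hydrogenolysis (H2, Pd/C, EtOAc, neutral) comes back to the route at 7, which is acylated at once.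

Step 5. What may go wrong:
- loss of chemoselectivity (acylation of the phenol, diacylation);
- slow acylation of the neopentyl-type primary OH, which gives the ester of 7 time to shift;
- ketene formation from 9 with loss of the (R) centre.

The fallback changes the approach from a selective mono-acylation to exhaustive acylation and selective unmasking. It sets out from 7. Excess 9 (2.5 equiv) with pyridine and a little DMAP at 0 °C should acylate both the primary OH and the phenol to give 2-[(2S)-2-hydroxy-1-{[(2R)-2-methylbutanoyl]oxy}-3-[(2-methylpropanoyl)oxy]propan-2-yl]-5-methylphenyl (2R)-2-methylbutanoate F7. The aryl ester, far more electrophilic than the two alkyl esters, is then cleaved with pyrrolidine (1.1 equiv, CH2Cl2, 0 °C), which comes back to the route at 10.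

## Further compounds

F1 | step 2 | diethyl 2-hydroxy-2-(2-hydroxy-4-methylphenyl)propanedioate | CCOC(=O)C(O)(C(=O)OCC)c1ccc(C)cc1O
F2 | step 2 | 2-(2-hydroxy-4-methylphenyl)propane-1,2,3-triol | OCC(O)(CO)c1ccc(C)cc1O
F3 | step 3 | ethyl 3-(benzyloxy)-2-oxopropanoate | CCOC(=O)C(=O)COCc1ccccc1
F4 | step 3 | ethyl (2R)-3-(benzyloxy)-2-hydroxy-2-(2-hydroxy-4-methylphenyl)propanoate | CCOC(=O)[C@](O)(COCc1ccccc1)c1ccc(C)cc1O
F5 | step 3 | (2S)-3-(benzyloxy)-2-(2-hydroxy-4-methylphenyl)propane-1,2-diol | OC[C@](O)(COCc1ccccc1)c1ccc(C)cc1O
F6 | step 3 | (2R)-3-(benzyloxy)-2-hydroxy-2-(2-hydroxy-4-methylphenyl)propyl 2-methylpropanoate | CC(C)C(=O)OC[C@](O)(COCc1ccccc1)c1ccc(C)cc1O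
F7 | step 5 | 2-[(2S)-2-hydroxy-1-{[(2R)-2-methylbutanoyl]oxy}-3-[(2-methylpropanoyl)oxy]propan-2-yl]-5-methylphenyl (2R)-2-methylbutanoate | CC[C@@H](C)C(=O)OC[C@@](O)(COC(=O)C(C)C)c1ccc(C)cc1OC(=O)[C@H](C)CC
A1 | alternative 1 | 2-[2-(benzyloxy)-4-methylphenyl]prop-2-en-1-yl 2-methylpropanoate | C=C(COC(=O)C(C)C)c1ccc(C)cc1OCc1ccccc1
A2 | alternative 1 | (2R)-2-[2-(benzyloxy)-4-methylphenyl]-2,3-dihydroxypropyl 2-methylpropanoate | OC[C@@](O)(COC(=O)C(C)C)c1ccc(C)cc1OCc1ccccc1
A3 | alternative 2 | 2-[2-(benzyloxy)-4-methylphenyl]propane-1,2,3-triol | OCC(O)(CO)c1ccc(C)cc1OCc1ccccc1
A4 | alternative 3 | 2-[2-(benzyloxy)-4-methylphenyl]prop-2-en-1-ol | C=C(CO)c1ccc(C)cc1OCc1ccccc1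
A5 | alternative 3 | [(2R)-2-[2-(benzyloxy)-4-methylphenyl]oxiran-2-yl]methanol | OC[C@@]1(CO1)c1ccc(C)cc1OCc1ccccc1
A6 | alternative 3 | [(2S)-2-[2-(benzyloxy)-4-methylphenyl]oxiran-2-yl]methyl (2R)-2-methylbutanoate | CC[C@@H](C)C(=O)OC[C@@]1(CO1)c1ccc(C)cc1OCc1ccccc1
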